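All runs are simulated with constants of no real substance, noise included.

We start with a subtraction, the easiest step these runs allow. The flasks, their readings and the questions are these.

| setting | Tuesday's | Thursday's | Sunday's | Wednesday's | Monday's |
|---|---|---|---|---|---|
| starting material | 120 mM | 60.0 mM | 120 mM | 120 mM | 120 mM |
| partner | 240 mM | 180 mM | 120 mM | 240 mM | 240 mM |
| catalyst | 1.20 mM | 1.20 mM | 1.20 mM | 1.20 mM | 1.20 mM |
| target |  |  |  | 36.0 mM |  |
| time |  |  |  |  | 52 min |

- Tuesday's run (time / min: [target] / mM): 0.52: 4.2; 1.2: 8.9; 2.6: 18.3; 5.8: 36.4; 13: 63.2
- Thursday's run (time / min: [target] / mM): 0.52: 3.1; 1.2: 6.1; 2.6: 12.6; 5.8: 25.8; 13: 45.2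
- Sunday's run (time / min: [target] / mM): 0.52: 3.2; 1.2: 6.0; 2.6: 13.2; 5.8: 27.1; 13: 47.1
- Wednesday's run (time / min: [target] / mM): 0.52: 39.1; 1.2: 44.1; 2.6: 51.8; 5.8: 66.4; 13: 87.2

(readings scatter by 0.4 mM)

- Overall: starting material + partner -> target, with catalyst as catalyst.
- Constant volume, constant temperature.
- The analysis sees a species whether free or bound.
- An order is taken over about fifteen percent of the charge, up and down.

- the power of [starting material] that the first rate follows, about the charge of the Tuesday's run; measure it at two percent of starting material made into target (one fixed amount of target, the same in the runs compared)
- the power of [partner] that the first rate follows, about the charge of the Tuesday's run; measure it at two percent of starting material made into target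
- target in the Monday's run at 52 min, as a share of the starting material charged

Tuesday's and Wednesday's flasks differ in the 36.0 mM of target charged to Wednesday's, so we subtract Tuesday's reading from Wednesday's at equal times. If both flasks make target alike, a stable target keeps that excess at its charge, but the excess reads 30.0 mM at 5.8 min and 24.0 mM at 13 min. We read this as a first-order loss of target and define the life of target, the time in which such an excess falls by a factor of e. The later reading gives 32.1 min, and the earlier one gives 31.8 min.

The second time is the filling time. Starting material is the limiting reagent, at 120 mM against 240 mM of partner, and Tuesday's early rate reads 7.42 mM min⁻¹, which would turn that charge in 16.2 min. This is about half the life, and 52 min is longer than either. Monday's flask has Tuesday's charge, so we place the mean target at 8.10 min and let it decay until 52 min. Our reckoning leaves 25.4 % of the charge. We reckon no orders of our own.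

The forecast gives orders of 0.35 in starting material and 0.42 in partner, and 81 % for Monday's flask, reading the falling rates as “mild product inhibition plus catalyst loss”. Our share is lower than the forecast's by 56 percentage points.

The simulation gives orders of 0.48 and 0.52, and 27.1 % for Monday's flask, from this scheme:

    catalyst + starting material ⇌ catalyst-substrate complex, settled at all times (113.0 M⁻¹)
    catalyst-substrate complex + partner ⇌ ternary complex, settled at all times (37.50 M⁻¹)
    ternary complex → target + catalyst (3.936 min⁻¹)
    target → decomposed product (0.03174 min⁻¹)
    starting material + partner → target (0.1266 M⁻¹ min⁻¹)

Wednesday's flask, at the fixed amount made, ran at 0.85 of Tuesday's 7.6 mM min⁻¹; its extra 36.0 mM over the life of 32.1 min is a loss of 1.12 mM min⁻¹, which leaves 0.852 of that rate. Monday's flask made target through the catalyst and also by the direct step from starting material and partner, which ran at 3.65 mM min⁻¹ at the charge; the 16.2 min filling time reckons the two together, and target went to decomposed product from the first target on. That loss step carried on past the filling time for 35.8 min, and at 52 min Monday's flask held 32.5 mM of target, 27.1 % of the charge.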